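The runs stem from a simulated flask from invented constants; scatter was added.

- Going from Monday's flask to Tuesday's, free catalyst rises by a factor of 1.52, but the target read at 20 h rises by 2.40, more than in proportion.

common to all: starting material 1.7 M; gas phase 200 mM (held); added ligand 3.5 mM
- Monday's: free catalyst 0.42 mM; impurity 0.20 mM; run made earlier
- Tuesday's: free catalyst 0.64 mM; impurity 0.20 mM; run made earlier
- Thursday's: free catalyst 0.85 mM; impurity 0.10 mM; run made earlier
- flask: free catalyst 0.85 mM; impurity 0.20 mM; time 20 h

- Monday's (time / h: target / %): 2.50: 0; 8.00: 4; 12.0: 2; 20.0: 5
- Tuesday's (time / h: target / %): 1.50: 0; 4.00: 0; 8.00: 5; 20.0: 12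
- Thursday's (time / h: target / %): 2.50: 1; 8.00: 10; 12.0: 10; 20.0: 13

(readings scatter by 1.5 percentage points)

- what was read earlier has a scatter of 1.5 percentage points, one standard deviation
- at the start none of the gas phase is in solution

- teal: doubling the transfer coefficient of the gas phase, all else as stated
- grey: doubling the amount of free catalyst, all else as stated
- amber: doubling the saturation concentration of gas phase, all else as stated

- target at 20 h, in percent of the starting material charged
- the change that raises the amount of target at 20 h, in percent of the starting material charged most ("none" if none brings more than 2 percentage points) (teal / grey / amber / none)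
- amount of target at 20 h, in percent of the starting material charged, after amber

- Suppose, as in an active-site titration, that each impurity kills one catalyst. Then define c*, the live catalyst, as free catalyst charged minus impurity charged: 0.220 mM on Monday, 0.440 mM on Tuesday, 0.750 mM on Thursday, and 0.650 mM in the new flask.
- From Monday to Tuesday c* rises by a factor of 2.00, against 2.40 for the target readings, and those carry a scatter of 1.5 percentage points on a reading of 5%.
- Now let G be the fraction of starting material turned to target by 20 h, per unit of c*. Monday reads 0.227 /mM, Tuesday 0.273 /mM and Thursday 0.173 /mM.
- Tuesday's G puts the new flask at 17.7%, Thursday's at 11.2%, so a constant G is the weak link: Thursday's is lower, and its target reads 10% at 12.0 h and 13% at 20.0 h.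
- Reforge that link by reading G between those two flasks at the flask's c*: 0.205 /mM. My own reckoning is then 13.3%, give or take the scatter.
- The forecast gives 13% (11% to 16%), with amber best at 20% (14% to 27%): “Raising the saturation concentration lifts both the gas supply and the dissolved level, so it should beat faster transfer.”
- The flask gives 13.6%, and amber comes first at 25.8%, which is 5.8 points above the forecast.

    free catalyst + added ligand ⇌ idle complex, settled at all times (K = 710 /M)
    starting material + dissolved gas + free catalyst → free catalyst + target (k = 9.10 /M²/min)
    starting material + target → side product (k = 7.60 × 10⁻⁴ /M/min)
    gas phase ⇌ dissolved gas, rate k4*(csat - [dissolved gas]) (kL = 0.00580 /min)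
    free catalyst + impurity → spent catalyst (k = 1700 /M/min)

- At 20.0 h the impurity, limiting reagent of the poisoning step, stands at 0%, and spent catalyst at 23.5% of the catalyst charged. So c* is 76.5% of the charge, held as free catalyst 24.1% and idle complex 52.3%, and G is 0.209 /mM. The neighbour charged with 0.014 M of added ligand has the same c* of 0.650 mM, yet gives 5.38%, a G of 0.0828 /mM, with free catalyst at 7.27% of the charge.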